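**Retrosynthetic overview** (numbering: C1≡C2–C3=C4–C5–C6(OAc)–C7(O)–C8–C9=C10–C11–C12(Br)–C13(O)–C14–C15)
1. Endgame on a preformed bromo-oxocene: acetate by acylation; C1–C5 enyne by chelation-controlled allylation of the C6 aldehyde, cross-metathesis with crotonaldehyde and Colvin homologation; Br at C12 by invertive substitution of the C12 alcohol.
2. The only ring, the oxocene O–C7–C8–C9=C10–C11–C12–C13, is disconnected at C10–C11: forward, a (Z)-alkenyllithium at C10 opens a terminal epoxide C11–C12 (8-endo) and frees the C12 alkoxide in the same operation.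
3. Enabling feature: C11 is the one ring CH2 lying between an sp2 carbon (C10 of the cis C9=C10 bond) and a heteroatom-bearing carbon (C12, Br reachable from OH), so C11–C12 can be an oxirane hanging from C13 and C10 a vinyl anion; the cis alkene and the ring oxygen in the tether ease eight-membered closure.
4. The acyclic ether precursor comes from (S)-glycidol (C6–C8), trimethylsilylacetylene (C9, C10) and (E)-pent-2-en-1-ol (C11–C15): epoxide alkynylation, Ir-catalysed allylic etherification (C13), epoxidation and hydrolytic kinetic resolution (C12), iodoalkyne semi-reduction.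
5. Ring order: one ring, formed in step 9.

Key step: step 9

Assumption: the (Sa,S,S) Ir–phosphoramidite catalyst is taken to give the (R)-branched ether and the (S,S)-(salen)Co catalyst to spare the (12R)-epoxide, by analogy with simple alkyl allyl carbonates and glycidyl-type epoxides; if either sense proves opposite, the antipodal catalyst is used.

**Route**

Step 1
Reactants: 1 (S)-glycidol
Product: 2 (2R)-2-{[(4-methoxyphenyl)methoxy]methyl}oxirane
Conditions: NaH, 4-methoxybenzyl chloride, Bu4NI (cat.), THF/DMF, 0 °C → rt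
Reagents that add atoms: 4-methoxybenzyl chloride, COc1ccc(CCl)cc1
Why: Williamson O-alkylation of the primary alkoxide; no bond at the stereocentre is touched (the descriptor changes from S to R only through the CIP priorities).

Step 2
Reactants: 2 (2R)-2-{[(4-methoxyphenyl)methoxy]methyl}oxirane; 3 ethynyltrimethylsilane
Product: 5 (2R)-1-[(4-methoxyphenyl)methoxy]-5-(trimethylsilyl)pent-4-yn-2-ol, via lithium (trimethylsilyl)acetylide 4 (not isolated)
Conditions: 3, n-BuLi, THF, −78 °C; BF3·OEt2; then 2, −78 °C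
Reagents that add atoms: none
Why: BF3-promoted opening of the terminal epoxide by the lithium acetylide at its CH2 terminus (Yamaguchi–Hirao alkynylation) installs C9–C10 and frees the C7 hydroxyl without touching the C7 stereocentre.

Step 3
Reactants: 6 (2E)-pent-2-en-1-ol
Product: 7 tert-butyl (2E)-pent-2-en-1-yl carbonate
Conditions: Boc2O, aq NaOH, Bu4NHSO4 (cat.), CH2Cl2, 0 °C → rt
Reagents that add atoms: di-tert-butyl dicarbonate, CC(C)(C)OC(=O)OC(=O)OC(C)(C)C
Why: Phase-transfer O-acylation of the primary allylic alcohol gives the ionisable carbonate needed for iridium allyl chemistry.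

Step 4
Reactants: 5 (2R)-1-[(4-methoxyphenyl)methoxy]-5-(trimethylsilyl)pent-4-yn-2-ol; 7 tert-butyl (2E)-pent-2-en-1-yl carbonate
Product: 9 {(4R)-5-[(4-methoxyphenyl)methoxy]-4-[(3R)-pent-1-en-3-yloxy]pent-1-yn-1-yl}trimethylsilane, via copper alkoxide 8 (not isolated)
Conditions: 5, n-BuLi, THF, 0 °C; CuI; then 7 (1.5 equiv), [Ir(cod)Cl]2 (2 mol %), (Sa,S,S)-O,O′-(1,1′-binaphthyl-2,2′-diyl) N,N-bis(1-phenylethyl)phosphoramidite (4 mol %), THF, rt
Reagents that add atoms: none
Why: Iridium-catalysed branch-selective allylic etherification, in which the copper alkoxide attacks the substituted terminus of the (π-allyl)Ir–phosphoramidite complex from outside the metal, forms the bis-secondary ether and sets C13 (R) by catalyst control.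

Step 5
Reactants: 9 {(4R)-5-[(4-methoxyphenyl)methoxy]-4-[(3R)-pent-1-en-3-yloxy]pent-1-yn-1-yl}trimethylsilane
Product: 10 2-[(1R)-1-({(2R)-1-[(4-methoxyphenyl)methoxy]-5-(trimethylsilyl)pent-4-yn-2-yl}oxy)propyl]oxirane (both epimers at the oxirane carbon C12)
Conditions: mCPBA (excess), CH2Cl2, 0 °C → rt
Reagents that add atoms: 3-chloroperoxybenzoic acid, OOC(=O)c1cccc(Cl)c1
Why: Prilezhaev epoxidation of the only C=C (silylalkyne and anisyl ring are inert); little facial control is expected at C12, so the epimers are resolved in the next step.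

Step 6
Reactants: 10 epoxide epimer mixture
Product: 11 (2R)-2-[(1R)-1-({(2R)-1-[(4-methoxyphenyl)methoxy]-5-(trimethylsilyl)pent-4-yn-2-yl}oxy)propyl]oxirane
Conditions: (S,S)-(salen)Co(OAc) (1 mol %; salen = N,N′-bis(3,5-di-tert-butylsalicylidene)-1,2-cyclohexanediamine dianion), H2O (0.55 equiv), THF, 0 °C → rt
Reagents that add atoms: none
Why: Jacobsen hydrolytic kinetic resolution: the chiral cobalt catalyst should hydrolyse the (12S)-epoxide to a separable diol and leave the (12R)-epoxide, so C12 is fixed by catalyst control.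

Step 7
Reactants: 11 (12R)-epoxide
Product: 12 (2R)-2-[(1R)-1-({(2R)-5-iodo-1-[(4-methoxyphenyl)methoxy]pent-4-yn-2-yl}oxy)propyl]oxirane
Conditions: N-iodosuccinimide, AgNO3 (10 mol %), DMF, rt, dark
Reagents that add atoms: N-iodosuccinimide, O=C1CCC(=O)N1I
Why: Silver-catalysed iododesilylation converts the alkynylsilane directly into the 1-iodoalkyne under neutral conditions that spare the epoxide.

Step 8
Reactants: 12 iodoalkyne
Product: 13 (2R)-2-[(1R)-1-({(2R,4Z)-5-iodo-1-[(4-methoxyphenyl)methoxy]pent-4-en-2-yl}oxy)propyl]oxirane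
Conditions: 2-nitrobenzenesulfonylhydrazide, Et3N, THF/i-PrOH, rt
Reagents that add atoms: none
Why: Diimide reduction delivers H2 syn across the iodoalkyne and should give the (Z)-alkenyl iodide; epoxide and PMB ether are inert.

Step 9
Reactants: 13 (Z)-alkenyl iodide epoxide
Product: 15 (2R,3R,8R)-2-ethyl-8-{[(4-methoxyphenyl)methoxy]methyl}-3,4,7,8-tetrahydro-2H-oxocin-3-ol, via (Z)-alkenyllithium 14 (not isolated)
Conditions: t-BuLi (2.1 equiv), Et2O, −78 °C; then BF3·OEt2 (1.5 equiv), −78 °C, 0.005 M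
Reagents that add atoms: none
Why: Proposed new method: iodine–lithium exchange gives the configurationally stable (Z)-alkenyllithium 14, whose carbanion carbon C10 opens the BF3-activated terminal oxirane at its CH2 terminus C11 in an SN2 fashion, so the C10–C11 bond, the oxocene and the free C12 alkoxide arise together; the closest known reaction types are the BF3-promoted intermolecular opening of terminal epoxides by alkenyl- and alkynyllithiums, the cyclisation of exchange-derived organolithiums onto tethered epoxides (small and common rings) and the SN2 closure of this ring size in enolate alkylations to 4-oxocenes, but an alkenyl anion–epoxide closure of an eight-membered ring has not been shown. The ring closes in the 8-endo-tet mode (both oxirane carbons end up in the ring; 7-exo attack at C12 would give an oxepene with an exocyclic CH2OH). No stereocentre is created: C12 keeps its (R) configuration because its C–O bond is untouched, C7 and C13 are spectators, and the Z geometry of C9=C10 is carried over from the alkenyl iodide with retention. The step needs C11 over C12 regioselectivity, secured by the unsubstituted terminus versus a secondary carbon inductively deactivated by the C13 ether oxygen, and ring closure over oligomerisation, secured by high dilution and by the cis alkene and ether oxygen in the tether, which remove transannular strain and two rotors.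

Step 10
Reactants: 15 oxocenol
Product: 16 (2R,3S,8R)-3-bromo-2-ethyl-8-{[(4-methoxyphenyl)methoxy]methyl}-3,4,7,8-tetrahydro-2H-oxocine
Conditions: CBr4, P(n-C8H17)3, toluene, 70 °C
Reagents that add atoms: carbon tetrabromide, BrC(Br)(Br)Br
Why: Appel-type bromination (alkoxyphosphonium salt, SN2 by bromide) should replace the C12 hydroxyl with inversion and give the 12S bromide trans to the C13 ethyl group.

Step 11
Reactants: 16 bromo-oxocene PMB ether
Product: 17 [(2R,3S,8R)-3-bromo-2-ethyl-3,4,7,8-tetrahydro-2H-oxocin-8-yl]methanol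
Conditions: DDQ, CH2Cl2/pH 7 buffer, 0 °C → rt
Reagents that add atoms: none
Why: Oxidative PMB cleavage (benzylic hydride abstraction, hemiacetal hydrolysis) frees the primary C6 alcohol without touching the bromide or the ring alkene.

Step 12
Reactants: 17 primary alcohol
Product: 18 (2R,3S,8R)-3-bromo-2-ethyl-3,4,7,8-tetrahydro-2H-oxocine-8-carbaldehyde
Conditions: Dess–Martin periodinane, CH2Cl2, rt
Reagents that add atoms: none
Why: Dess–Martin oxidation gives the α-alkoxy aldehyde under neutral conditions that should not epimerise C7.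

Step 13
Reactants: 18 aldehyde
Product: 19 (1R)-1-[(2R,3S,8R)-3-bromo-2-ethyl-3,4,7,8-tetrahydro-2H-oxocin-8-yl]but-3-en-1-ol
Conditions: CH2=CHCH2SnBu3, MgBr2·OEt2, CH2Cl2, −78 → −20 °C
Reagents that add atoms: allyltributylstannane, C=CC[Sn](CCCC)(CCCC)CCCC
Why: Chelation-controlled allylstannane addition (Keck allylation, Cram-chelate model): MgBr2 bridges the aldehyde and ring oxygens and the allyl group adds to the face opposite ring carbon C8, which gives the 6R (threo) carbinol.

Step 14
Reactants: 19 homoallylic alcohol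
Product: 20 (2E,5R)-5-[(2R,3S,8R)-3-bromo-2-ethyl-3,4,7,8-tetrahydro-2H-oxocin-8-yl]-5-hydroxypent-2-enal
Conditions: crotonaldehyde (5 equiv), second-generation Grubbs catalyst (H2IMes)(PCy3)Cl2Ru=CHPh (5 mol %), CH2Cl2, 40 °C
Reagents that add atoms: (E)-but-2-enal, C/C=C/C=O
Why: Olefin cross-metathesis of the terminal alkene with the electron-poor enal should give the E-enal, the substituted cis ring alkene being much less reactive.

Step 15
Reactants: 20 enal
Product: 21 (1R,3E)-1-[(2R,3S,8R)-3-bromo-2-ethyl-3,4,7,8-tetrahydro-2H-oxocin-8-yl]hex-3-en-5-yn-1-ol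
Conditions: Me3SiCHN2 (2.5 equiv), LiN(i-Pr)2 (2.5 equiv), THF, −78 → 0 °C
Reagents that add atoms: trimethylsilyldiazomethane, C[Si](C)(C)C=[N+]=[N-]
Why: Colvin rearrangement (one-carbon homologation with lithiated trimethylsilyldiazomethane) turns the CHO into the terminal alkyne and leaves the E alkene untouched; the extra equivalent covers the free hydroxyl.

Step 16
Reactants: 21 deacetyl compound
Product: 22 (1R,3E)-1-[(2R,3S,8R)-3-bromo-2-ethyl-3,4,7,8-tetrahydro-2H-oxocin-8-yl]hex-3-en-5-yn-1-yl acetate (target)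
Conditions: Ac2O, pyridine, DMAP (cat.), CH2Cl2, rt
Reagents that add atoms: acetic anhydride, CC(=O)OC(C)=O
Why: DMAP-catalysed acetylation of the only hydroxyl completes the target.

**Compound list**
1 | (S)-glycidol, (2S)-oxiran-2-ylmethanol | OC[C@H]1CO1 | starting material
2 | (2R)-2-{[(4-methoxyphenyl)methoxy]methyl}oxirane | COc1ccc(COC[C@H]2CO2)cc1 | intermediate
3 | ethynyltrimethylsilane | C#C[Si](C)(C)C | starting material
4 | lithium (trimethylsilyl)acetylide | [Li]C#C[Si](C)(C)C | intermediate (not isolated)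
5 | (2R)-1-[(4-methoxyphenyl)methoxy]-5-(trimethylsilyl)pent-4-yn-2-ol | COc1ccc(COC[C@H](O)CC#C[Si](C)(C)C)cc1 | intermediate
6 | (2E)-pent-2-en-1-ol | CC/C=C/CO | starting material
7 | tert-butyl (2E)-pent-2-en-1-yl carbonate | CC/C=C/COC(=O)OC(C)(C)C | intermediate
8 | copper (2R)-1-[(4-methoxyphenyl)methoxy]-5-(trimethylsilyl)pent-4-yn-2-olate (monovalent copper) | COc1ccc(COC[C@H](O[Cu])CC#C[Si](C)(C)C)cc1 | intermediate (not isolated)
9 | {(4R)-5-[(4-methoxyphenyl)methoxy]-4-[(3R)-pent-1-en-3-yloxy]pent-1-yn-1-yl}trimethylsilane | COc1ccc(COC[C@@H](CC#C[Si](C)(C)C)O[C@H](CC)C=C)cc1 | intermediate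
10 | 2-[(1R)-1-({(2R)-1-[(4-methoxyphenyl)methoxy]-5-(trimethylsilyl)pent-4-yn-2-yl}oxy)propyl]oxirane, both C12 epimers | COc1ccc(COC[C@@H](CC#C[Si](C)(C)C)O[C@H](CC)C2CO2)cc1 | intermediate
11 | (2R)-2-[(1R)-1-({(2R)-1-[(4-methoxyphenyl)methoxy]-5-(trimethylsilyl)pent-4-yn-2-yl}oxy)propyl]oxirane | COc1ccc(COC[C@@H](CC#C[Si](C)(C)C)O[C@H](CC)[C@H]2CO2)cc1 | intermediate
12 | (2R)-2-[(1R)-1-({(2R)-5-iodo-1-[(4-methoxyphenyl)methoxy]pent-4-yn-2-yl}oxy)propyl]oxirane | COc1ccc(COC[C@@H](CC#CI)O[C@H](CC)[C@H]2CO2)cc1 | intermediate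
13 | (2R)-2-[(1R)-1-({(2R,4Z)-5-iodo-1-[(4-methoxyphenyl)methoxy]pent-4-en-2-yl}oxy)propyl]oxirane | COc1ccc(COC[C@@H](C/C=C\I)O[C@H](CC)[C@H]2CO2)cc1 | intermediate
14 | {(1Z,4R)-5-[(4-methoxyphenyl)methoxy]-4-{(1R)-1-[(2R)-oxiran-2-yl]propoxy}pent-1-en-1-yl}lithium | COc1ccc(COC[C@@H](C/C=C\[Li])O[C@H](CC)[C@H]2CO2)cc1 | intermediate (not isolated)
15 | (2R,3R,8R)-2-ethyl-8-{[(4-methoxyphenyl)methoxy]methyl}-3,4,7,8-tetrahydro-2H-oxocin-3-ol | COc1ccc(COC[C@H]2C/C=C\C[C@@H](O)[C@@H](CC)O2)cc1 | intermediate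
16 | (2R,3S,8R)-3-bromo-2-ethyl-8-{[(4-methoxyphenyl)methoxy]methyl}-3,4,7,8-tetrahydro-2H-oxocine | COc1ccc(COC[C@H]2C/C=C\C[C@H](Br)[C@@H](CC)O2)cc1 | intermediate
17 | [(2R,3S,8R)-3-bromo-2-ethyl-3,4,7,8-tetrahydro-2H-oxocin-8-yl]methanol | OC[C@H]1C/C=C\C[C@H](Br)[C@@H](CC)O1 | intermediate
18 | (2R,3S,8R)-3-bromo-2-ethyl-3,4,7,8-tetrahydro-2H-oxocine-8-carbaldehyde | O=C[C@H]1C/C=C\C[C@H](Br)[C@@H](CC)O1 | intermediate
19 | (1R)-1-[(2R,3S,8R)-3-bromo-2-ethyl-3,4,7,8-tetrahydro-2H-oxocin-8-yl]but-3-en-1-ol | C=CC[C@@H](O)[C@H]1C/C=C\C[C@H](Br)[C@@H](CC)O1 | intermediate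
20 | (2E,5R)-5-[(2R,3S,8R)-3-bromo-2-ethyl-3,4,7,8-tetrahydro-2H-oxocin-8-yl]-5-hydroxypent-2-enal | O=C/C=C/C[C@@H](O)[C@H]1C/C=C\C[C@H](Br)[C@@H](CC)O1 | intermediate
21 | (1R,3E)-1-[(2R,3S,8R)-3-bromo-2-ethyl-3,4,7,8-tetrahydro-2H-oxocin-8-yl]hex-3-en-5-yn-1-ol | C#C/C=C/C[C@@H](O)[C@H]1C/C=C\C[C@H](Br)[C@@H](CC)O1 | intermediate
22 | (1R,3E)-1-[(2R,3S,8R)-3-bromo-2-ethyl-3,4,7,8-tetrahydro-2H-oxocin-8-yl]hex-3-en-5-yn-1-yl acetate | C#C/C=C/C[C@@H](OC(C)=O)[C@H]1C/C=C\C[C@H](Br)[C@@H](CC)O1 | target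

**Step count:** 16 steps in total; longest linear sequence 15 steps (1, 2, 4–16; step 3 is a one-step branch).

**Steps most likely to fail, with fallbacks**

Step 9 (proposed new method). The alkenyllithium may be protonated or may react intermolecularly before it closes the ring. It may also attack C12 (7-exo), and the BF3-activated epoxide may be opened by iodide or by a neighbouring ether oxygen instead. The fallback uses known chemistry, sets out from 11 and returns at 15. CH2=CHMgBr with CuI (cat.) in THF at −40 °C opens the epoxide at C11, which makes the C10–C11 bond intermolecularly and gives (3R,4R)-3-({(2R)-1-[(4-methoxyphenyl)methoxy]-5-(trimethylsilyl)pent-4-yn-2-yl}oxy)hept-6-en-4-ol F1. K2CO3 in MeOH removes the silyl group to give the terminal alkyne F2. H2 over Lindlar catalyst (Pd/CaCO3/Pb(OAc)2, quinoline) gives the diene F3. Ring-closing metathesis with the second-generation Grubbs catalyst (CH2Cl2, 40 °C, high dilution) then closes the oxocene at C9=C10 and should give 15, a closure well precedented for bis-allylic ethers of this type with gauche O–C–C–O units.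

Step 4. With a hindered β-alkoxy secondary alkoxide the allylation may be slow, and branch selectivity and catalyst-controlled diastereoselectivity at C13 may erode. The fallback sets out from 5 and returns at 9. The sodium alkoxide of 5 (NaH, THF, 0 °C) is alkylated with methyl (2S)-2-{[(trifluoromethyl)sulfonyl]oxy}butanoate F4 (from commercial methyl (2S)-2-hydroxybutanoate, Tf2O, 2,6-lutidine, CH2Cl2, −78 °C) by SN2 displacement with inversion, giving the (R)-alkoxy ester F5. i-Bu2AlH (CH2Cl2, −78 °C) gives the aldehyde F6, and Ph3P=CH2 (Ph3PCH3Br, KOt-Bu, THF, 0 °C) gives 9. Here C13 comes from the chiral pool instead of from catalyst control.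

Step 13. Chelation by the hindered di-secondary ring oxygen may be incomplete, so that open (Felkin or Cornforth) transition states compete and facial selectivity at C6 drops. The fallback sets out from 18 and returns at 19. CH2=CHCH2MgBr (Et2O, −78 °C) gives the C6-epimeric alcohols 1-[(2R,3S,8R)-3-bromo-2-ethyl-3,4,7,8-tetrahydro-2H-oxocin-8-yl]but-3-en-1-ol F7. Dess–Martin periodinane gives the allyl ketone F8. LiBH(s-Bu)3 (THF, −78 °C) should then reduce it under Felkin–Anh control (C7–O bond antiperiplanar to the incoming hydride) to the 6R alcohol 19.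

**Further compounds**
F1 | step 9 | (3R,4R)-3-({(2R)-1-[(4-methoxyphenyl)methoxy]-5-(trimethylsilyl)pent-4-yn-2-yl}oxy)hept-6-en-4-ol | COc1ccc(COC[C@@H](CC#C[Si](C)(C)C)O[C@H](CC)[C@H](O)CC=C)cc1
F2 | step 9 | (3R,4R)-3-({(2R)-1-[(4-methoxyphenyl)methoxy]pent-4-yn-2-yl}oxy)hept-6-en-4-ol | COc1ccc(COC[C@@H](CC#C)O[C@H](CC)[C@H](O)CC=C)cc1
F3 | step 9 | (3R,4R)-3-({(2R)-1-[(4-methoxyphenyl)methoxy]pent-4-en-2-yl}oxy)hept-6-en-4-ol | COc1ccc(COC[C@@H](CC=C)O[C@H](CC)[C@H](O)CC=C)cc1
F4 | step 4 | methyl (2S)-2-{[(trifluoromethyl)sulfonyl]oxy}butanoate | CC[C@H](OS(=O)(=O)C(F)(F)F)C(=O)OC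
F5 | step 4 | methyl (2R)-2-({(2R)-1-[(4-methoxyphenyl)methoxy]-5-(trimethylsilyl)pent-4-yn-2-yl}oxy)butanoate | COc1ccc(COC[C@@H](CC#C[Si](C)(C)C)O[C@H](CC)C(=O)OC)cc1
F6 | step 4 | (2R)-2-({(2R)-1-[(4-methoxyphenyl)methoxy]-5-(trimethylsilyl)pent-4-yn-2-yl}oxy)butanal | COc1ccc(COC[C@@H](CC#C[Si](C)(C)C)O[C@H](CC)C=O)cc1
F7 | step 13 | 1-[(2R,3S,8R)-3-bromo-2-ethyl-3,4,7,8-tetrahydro-2H-oxocin-8-yl]but-3-en-1-ol, both C1 epimers | C=CCC(O)[C@H]1C/C=C\C[C@H](Br)[C@@H](CC)O1
F8 | step 13 | 1-[(2R,3S,8R)-3-bromo-2-ethyl-3,4,7,8-tetrahydro-2H-oxocin-8-yl]but-3-en-1-one | C=CCC(=O)[C@H]1C/C=C\C[C@H](Br)[C@@H](CC)O1
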